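**Retrosynthetic overview**
- Target ⇐ global hydrogenolysis (17 benzyl ethers, 3 aryl bromides) ⇐ double galloylation of a protected diol.
- Chain C1–flavan C6 bond ⇐ Friedel–Crafts opening, with inversion, of a (2S,3R)-cis-1,3-diaryl epoxide by C6 of 8-bromo-penta-O-benzyl-epigallocatechin; bromines block C8 and the phloroglucinol ring of the electrophile.
- Both halves ⇐ one (Z)-1,3-diarylpropene, epoxidised with the (S,S)-Mn(salen) catalyst for the flavan half and the (R,R)-catalyst for the chain half.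
- Ring order: all benzene rings are bought; the key step makes an oxirane and then pyran ring C in one operation on the free-phenol Z-olefin; a second oxirane is made later and opened in the coupling.
- Z-olefin ⇐ Lindlar reduction ⇐ propargyl phenol ⇐ acetylide addition and ionic deoxygenation from two benzaldehydes.

Assumption: the SMILES is read as (2R,3R) in the flavan unit and (1R,2S) in the 1,1,3-triarylpropan-2-yl chain, attached at C6 of ring A. Ring D is the 2,4,6-trioxygenated chain ring and ring E the 3,4,5-trioxygenated chain ring.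

**Route**

Step 1
Reactants: 1 2,4,6-trihydroxybenzaldehyde
Product: 2 2,4-bis(benzyloxy)-6-hydroxybenzaldehyde
Conditions: BnBr (2.05 equiv), K2CO3 (2.2 equiv), DMF, 0 °C → rt
Reagents that add atoms: benzyl bromide, BrCc1ccccc1
Why: Williamson etherification alkylates the 4-OH and one ortho-OH, while the remaining ortho-OH is hydrogen-bonded to the formyl group, is the least nucleophilic and stays free.

Step 2
Reactants: 3 3,4,5-tris(benzyloxy)benzaldehyde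
Product: 4 1,2,3-tris(benzyloxy)-5-ethynylbenzene
Conditions: dimethyl (1-diazo-2-oxopropyl)phosphonate (1.3 equiv), K2CO3 (2 equiv), MeOH/THF (1:1), 0 °C → rt
Reagents that add atoms: dimethyl (1-diazo-2-oxopropyl)phosphonate, CC(=O)C(=[N+]=[N-])P(=O)(OC)OC
Why: Ohira–Bestmann (Seyferth–Gilbert) homologation turns the aldehyde into the terminal alkyne under mild base that leaves the benzyl ethers untouched.

Step 3
Reactants: 2 2,4-bis(benzyloxy)-6-hydroxybenzaldehyde; 4 1,2,3-tris(benzyloxy)-5-ethynylbenzene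
Product: 6 3,5-bis(benzyloxy)-2-{3-[3,4,5-tris(benzyloxy)phenyl]prop-2-yn-1-yl}phenol, via propargylic alcohol 5 (not isolated)
Conditions: 4 (2.2 equiv), n-BuLi (2.1 equiv), THF, −78 °C; then 2, −78 °C → rt; H2O; crude 5: Et3SiH (3 equiv), TFA (5 equiv), CH2Cl2, −78 → −30 °C
Reagents that add atoms: none
Why: Acetylide 1,2-addition to the aldehyde (the first equivalent only deprotonates the phenol) is followed by ionic hydrogenation, in which TFA ionises the doubly activated benzylic-propargylic alcohol to an o-quinone-methide-type cation that Et3SiH reduces to CH2, removing the transient racemic carbinol centre.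

Step 4
Reactants: 6 3,5-bis(benzyloxy)-2-{3-[3,4,5-tris(benzyloxy)phenyl]prop-2-yn-1-yl}phenol
Product: 7 3,5-bis(benzyloxy)-2-{(Z)-3-[3,4,5-tris(benzyloxy)phenyl]prop-2-en-1-yl}phenol
Conditions: H2 (1 atm), Pd/CaCO3 poisoned with Pb(OAc)2, quinoline, EtOAc, rt
Reagents that add atoms: none
Why: Lindlar semi-hydrogenation adds H2 syn to the alkyne on the poisoned catalyst and gives the Z-olefin without cleaving benzyl ethers.

Step 5 (key step)
Reactants: 7 3,5-bis(benzyloxy)-2-{(Z)-3-[3,4,5-tris(benzyloxy)phenyl]prop-2-en-1-yl}phenol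
Product: 9 (2R,3R)-5,7-bis(benzyloxy)-2-[3,4,5-tris(benzyloxy)phenyl]chroman-3-ol, via epoxy phenol 8 (not isolated)
Conditions: (S,S)-[N,N'-bis(3,5-di-tert-butylsalicylidene)-1,2-cyclohexanediaminato]MnCl (5 mol %), NMO (5 equiv), mCPBA (1.5 equiv), CH2Cl2, −78 °C; then CSA (10 mol %), −78 → 0 °C
Reagents that add atoms: mCPBA, OOC(=O)c1cccc(Cl)c1
Why: Proposed new method: a Jacobsen–Katsuki epoxidation run on the free phenol at −78 °C (where uncatalysed epoxidation and phenol oxidation are slow) should give the (2R,3S)-cis-epoxide 8 with the facial sense known for cis-β-alkylstyrenes and indene with the (S,S)-catalyst, and acid then triggers 6-endo SN2-type attack of the phenol at the benzylic carbon with inversion, so that the oxirane and pyran ring C are both formed in one flask and C2 (R) and C3 (R) are set 2,3-cis; the closest known reactions are the Mn(salen) epoxidation of cis-β-substituted styrenes and the acid-catalysed 6-endo cyclisation of 2-(3-aryloxiranylmethyl)phenols to flavan-3-ols.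

Step 6
Reactants: 9 (2R,3R)-5,7-bis(benzyloxy)-2-[3,4,5-tris(benzyloxy)phenyl]chroman-3-ol
Product: 10 (2R,3R)-5,7-bis(benzyloxy)-8-bromo-2-[3,4,5-tris(benzyloxy)phenyl]chroman-3-ol
Conditions: NBS (1.0 equiv), CH2Cl2, −78 → −20 °C
Reagents that add atoms: N-bromosuccinimide, BrN1C(=O)CCC1=O
Why: Electrophilic aromatic bromination of 5,7-bis(benzyloxy)flavans goes to the less crowded C8, which leaves C6 as the only free position of ring A and does not touch the stereocentres.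

Step 7
Reactants: 7 3,5-bis(benzyloxy)-2-{(Z)-3-[3,4,5-tris(benzyloxy)phenyl]prop-2-en-1-yl}phenol
Product: 11 1,3,5-tris(benzyloxy)-2-{(Z)-3-[3,4,5-tris(benzyloxy)phenyl]prop-2-en-1-yl}benzene
Conditions: BnBr (1.2 equiv), K2CO3 (1.5 equiv), DMF, rt
Reagents that add atoms: benzyl bromide, BrCc1ccccc1
Why: Williamson etherification of the single phenol proceeds under conditions that do not isomerise the Z-olefin.

Step 8
Reactants: 11 1,3,5-tris(benzyloxy)-2-{(Z)-3-[3,4,5-tris(benzyloxy)phenyl]prop-2-en-1-yl}benzene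
Product: 12 1,3,5-tris(benzyloxy)-2,4-dibromo-6-{(Z)-3-[3,4,5-tris(benzyloxy)phenyl]prop-2-en-1-yl}benzene
Conditions: NBS (2.1 equiv), CH2Cl2, −78 °C, dark
Reagents that add atoms: N-bromosuccinimide, BrN1C(=O)CCC1=O
Why: Electrophilic aromatic bromination of the phloroglucinol triether ring D is far faster than any reaction of the olefin or ring E, and the two bromines block ring D so that the later epoxide cannot alkylate itself.

Step 9
Reactants: 12 1,3,5-tris(benzyloxy)-2,4-dibromo-6-{(Z)-3-[3,4,5-tris(benzyloxy)phenyl]prop-2-en-1-yl}benzene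
Product: 13 (2S,3R)-2-[2,4,6-tris(benzyloxy)-3,5-dibromobenzyl]-3-[3,4,5-tris(benzyloxy)phenyl]oxirane
Conditions: (R,R)-[N,N'-bis(3,5-di-tert-butylsalicylidene)-1,2-cyclohexanediaminato]MnCl (5 mol %), NMO (5 equiv), mCPBA (1.5 equiv), CH2Cl2, −78 °C; filtration through basic alumina, used crude
Reagents that add atoms: mCPBA, OOC(=O)c1cccc(Cl)c1
Why: Jacobsen–Katsuki epoxidation with the (R,R)-catalyst attacks the opposite olefin face to step 5 and sets the (2S,3R)-cis-epoxide (benzylic carbon R).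

Step 10
Reactants: 10 (2R,3R)-5,7-bis(benzyloxy)-8-bromo-2-[3,4,5-tris(benzyloxy)phenyl]chroman-3-ol; 13 (2S,3R)-2-[2,4,6-tris(benzyloxy)-3,5-dibromobenzyl]-3-[3,4,5-tris(benzyloxy)phenyl]oxirane
Product: 14 (1R,2S)-1-{(2R,3R)-5,7-bis(benzyloxy)-8-bromo-3-hydroxy-2-[3,4,5-tris(benzyloxy)phenyl]chroman-6-yl}-1-[3,4,5-tris(benzyloxy)phenyl]-3-[2,4,6-tris(benzyloxy)-3,5-dibromophenyl]propan-2-ol
Conditions: 10 (1.5 equiv), HFIP/CH2Cl2 (1:1), 0 °C → rt
Reagents that add atoms: none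
Why: In this Friedel–Crafts epoxide arylation HFIP activates the epoxide by hydrogen bonding and C6, the only free position of ring A, opens it at the benzylic carbon in an SN2-type process with inversion, which sets chain C1 (R) while chain C2 (S) comes unchanged from the epoxide.

Step 11
Reactants: 14 (1R,2S)-1-{(2R,3R)-5,7-bis(benzyloxy)-8-bromo-3-hydroxy-2-[3,4,5-tris(benzyloxy)phenyl]chroman-6-yl}-1-[3,4,5-tris(benzyloxy)phenyl]-3-[2,4,6-tris(benzyloxy)-3,5-dibromophenyl]propan-2-ol; 15 3,4,5-tris(benzyloxy)benzoic acid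
Product: 16 (1R,2S)-1-{(2R,3R)-5,7-bis(benzyloxy)-8-bromo-3-[3,4,5-tris(benzyloxy)benzoyloxy]-2-[3,4,5-tris(benzyloxy)phenyl]chroman-6-yl}-1-[3,4,5-tris(benzyloxy)phenyl]-3-[2,4,6-tris(benzyloxy)-3,5-dibromophenyl]propan-2-yl 3,4,5-tris(benzyloxy)benzoate
Conditions: 15 (3 equiv), DCC (3.3 equiv), DMAP (1 equiv), CH2Cl2, rt → 40 °C
Reagents that add atoms: none
Why: Steglich esterification acylates both secondary alcohols at oxygen, so all four stereocentres are retained.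

Step 12
Reactants: 16 (1R,2S)-1-{(2R,3R)-5,7-bis(benzyloxy)-8-bromo-3-[3,4,5-tris(benzyloxy)benzoyloxy]-2-[3,4,5-tris(benzyloxy)phenyl]chroman-6-yl}-1-[3,4,5-tris(benzyloxy)phenyl]-3-[2,4,6-tris(benzyloxy)-3,5-dibromophenyl]propan-2-yl 3,4,5-tris(benzyloxy)benzoate
Product: 17 (1R,2S)-1-[(2R,3R)-5,7-dihydroxy-3-(3,4,5-trihydroxybenzoyloxy)-2-(3,4,5-trihydroxyphenyl)chroman-6-yl]-1-(3,4,5-trihydroxyphenyl)-3-(2,4,6-trihydroxyphenyl)propan-2-yl 3,4,5-trihydroxybenzoate (target)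
Conditions: H2 (1 atm), Pd(OH)2/C, NaOAc (3.3 equiv), THF/MeOH (1:1), rt; filtration under Ar, Sephadex LH-20
Reagents that add atoms: none
Why: Hydrogenolysis over Pd(OH)2/C cleaves the seventeen benzyl ethers and the three aryl C–Br bonds, while the chroman C–O bond, the two esters and the stereocentres survive under buffered conditions as in benzyl-protected catechin gallate deprotections.

**Compound list**

1 | 2,4,6-trihydroxybenzaldehyde | O=Cc1c(O)cc(O)cc1O | starting material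
2 | 2,4-bis(benzyloxy)-6-hydroxybenzaldehyde | O=Cc1c(O)cc(OCc2ccccc2)cc1OCc1ccccc1 | intermediate
3 | 3,4,5-tris(benzyloxy)benzaldehyde | O=Cc1cc(OCc2ccccc2)c(OCc2ccccc2)c(OCc2ccccc2)c1 | starting material
4 | 1,2,3-tris(benzyloxy)-5-ethynylbenzene | C#Cc1cc(OCc2ccccc2)c(OCc2ccccc2)c(OCc2ccccc2)c1 | intermediate
5 | rac-1-[2,4-bis(benzyloxy)-6-hydroxyphenyl]-3-[3,4,5-tris(benzyloxy)phenyl]prop-2-yn-1-ol (racemic) | OC(C#Cc1cc(OCc2ccccc2)c(OCc2ccccc2)c(OCc2ccccc2)c1)c1c(O)cc(OCc2ccccc2)cc1OCc1ccccc1 | intermediate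
6 | 3,5-bis(benzyloxy)-2-{3-[3,4,5-tris(benzyloxy)phenyl]prop-2-yn-1-yl}phenol | Oc1cc(OCc2ccccc2)cc(OCc2ccccc2)c1CC#Cc1cc(OCc2ccccc2)c(OCc2ccccc2)c(OCc2ccccc2)c1 | intermediate
7 | 3,5-bis(benzyloxy)-2-{(Z)-3-[3,4,5-tris(benzyloxy)phenyl]prop-2-en-1-yl}phenol | Oc1cc(OCc2ccccc2)cc(OCc2ccccc2)c1C/C=C\c1cc(OCc2ccccc2)c(OCc2ccccc2)c(OCc2ccccc2)c1 | intermediate
8 | 3,5-bis(benzyloxy)-2-{[(2R,3S)-3-(3,4,5-tris(benzyloxy)phenyl)oxiran-2-yl]methyl}phenol | Oc1cc(OCc2ccccc2)cc(OCc2ccccc2)c1C[C@H]1O[C@H]1c1cc(OCc2ccccc2)c(OCc2ccccc2)c(OCc2ccccc2)c1 | intermediate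
9 | (2R,3R)-5,7-bis(benzyloxy)-2-[3,4,5-tris(benzyloxy)phenyl]chroman-3-ol (penta-O-benzyl-(−)-epigallocatechin) | O[C@@H]1Cc2c(OCc3ccccc3)cc(OCc3ccccc3)cc2O[C@@H]1c1cc(OCc2ccccc2)c(OCc2ccccc2)c(OCc2ccccc2)c1 | intermediate
10 | (2R,3R)-5,7-bis(benzyloxy)-8-bromo-2-[3,4,5-tris(benzyloxy)phenyl]chroman-3-ol | O[C@@H]1Cc2c(OCc3ccccc3)cc(OCc3ccccc3)c(Br)c2O[C@@H]1c1cc(OCc2ccccc2)c(OCc2ccccc2)c(OCc2ccccc2)c1 | intermediate
11 | 1,3,5-tris(benzyloxy)-2-{(Z)-3-[3,4,5-tris(benzyloxy)phenyl]prop-2-en-1-yl}benzene | C(/C=C\c1cc(OCc2ccccc2)c(OCc2ccccc2)c(OCc2ccccc2)c1)c1c(OCc2ccccc2)cc(OCc2ccccc2)cc1OCc1ccccc1 | intermediate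
12 | 1,3,5-tris(benzyloxy)-2,4-dibromo-6-{(Z)-3-[3,4,5-tris(benzyloxy)phenyl]prop-2-en-1-yl}benzene | C(/C=C\c1cc(OCc2ccccc2)c(OCc2ccccc2)c(OCc2ccccc2)c1)c1c(OCc2ccccc2)c(Br)c(OCc2ccccc2)c(Br)c1OCc1ccccc1 | intermediate
13 | (2S,3R)-2-[2,4,6-tris(benzyloxy)-3,5-dibromobenzyl]-3-[3,4,5-tris(benzyloxy)phenyl]oxirane | C([C@@H]1O[C@@H]1c1cc(OCc2ccccc2)c(OCc2ccccc2)c(OCc2ccccc2)c1)c1c(OCc2ccccc2)c(Br)c(OCc2ccccc2)c(Br)c1OCc1ccccc1 | intermediate
14 | (1R,2S)-1-{(2R,3R)-5,7-bis(benzyloxy)-8-bromo-3-hydroxy-2-[3,4,5-tris(benzyloxy)phenyl]chroman-6-yl}-1-[3,4,5-tris(benzyloxy)phenyl]-3-[2,4,6-tris(benzyloxy)-3,5-dibromophenyl]propan-2-ol | O[C@@H](Cc1c(OCc2ccccc2)c(Br)c(OCc2ccccc2)c(Br)c1OCc1ccccc1)[C@H](c1cc(OCc2ccccc2)c(OCc2ccccc2)c(OCc2ccccc2)c1)c1c(OCc2ccccc2)c(Br)c2c(c1OCc1ccccc1)C[C@@H](O)[C@@H](c1cc(OCc3ccccc3)c(OCc3ccccc3)c(OCc3ccccc3)c1)O2 | intermediate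
15 | 3,4,5-tris(benzyloxy)benzoic acid | OC(=O)c1cc(OCc2ccccc2)c(OCc2ccccc2)c(OCc2ccccc2)c1 | starting material
16 | (1R,2S)-1-{(2R,3R)-5,7-bis(benzyloxy)-8-bromo-3-[3,4,5-tris(benzyloxy)benzoyloxy]-2-[3,4,5-tris(benzyloxy)phenyl]chroman-6-yl}-1-[3,4,5-tris(benzyloxy)phenyl]-3-[2,4,6-tris(benzyloxy)-3,5-dibromophenyl]propan-2-yl 3,4,5-tris(benzyloxy)benzoate | O=C(O[C@@H](Cc1c(OCc2ccccc2)c(Br)c(OCc2ccccc2)c(Br)c1OCc1ccccc1)[C@H](c1cc(OCc2ccccc2)c(OCc2ccccc2)c(OCc2ccccc2)c1)c1c(OCc2ccccc2)c(Br)c2c(c1OCc1ccccc1)C[C@@H](OC(=O)c1cc(OCc3ccccc3)c(OCc3ccccc3)c(OCc3ccccc3)c1)[C@@H](c1cc(OCc3ccccc3)c(OCc3ccccc3)c(OCc3ccccc3)c1)O2)c1cc(OCc2ccccc2)c(OCc2ccccc2)c(OCc2ccccc2)c1 | intermediate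
17 | (1R,2S)-1-[(2R,3R)-5,7-dihydroxy-3-(3,4,5-trihydroxybenzoyloxy)-2-(3,4,5-trihydroxyphenyl)chroman-6-yl]-1-(3,4,5-trihydroxyphenyl)-3-(2,4,6-trihydroxyphenyl)propan-2-yl 3,4,5-trihydroxybenzoate | O=C(O[C@@H](Cc1c(O)cc(O)cc1O)[C@H](c1cc(O)c(O)c(O)c1)c1c(O)cc2c(c1O)C[C@@H](OC(=O)c1cc(O)c(O)c(O)c1)[C@@H](c1cc(O)c(O)c(O)c1)O2)c1cc(O)c(O)c(O)c1 | target

**Totals and risks**

Total step count: 12. Longest linear sequence: 9 steps (steps 1, 3, 4, 7, 8, 9, 10, 11, 12).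

Steps most likely to fail:

1. Step 10 (Friedel–Crafts coupling). C6 of 10 is crowded and deactivated by the bromine. The epoxide may rearrange to a ketone or open by an SN1 path with loss of configuration. Fallback: form the C–C bond before ring C is closed. It sets out from 6: ortho-bromination of the phenol (NBS, cat. i-Pr2NH, CH2Cl2) gives bromo phenol F3. Its only free ring position is para to the free OH, more nucleophilic and less crowded, and opens 13 in HFIP to give alkyne adduct F4. Lindlar semi-hydrogenation gives Z-olefin F5. The epoxidation and ring-closure cascade of step 5 with the (S,S)-catalyst then closes ring C, and the route is rejoined at 14.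

2. Step 5 (epoxidation and ring closure on the free phenol). The phenol may be oxidised or bind the catalyst. The cis-epoxide may leak to the trans isomer, or close 5-exo. Fallback: separate the two ring-forming events with a silyl mask. It sets out from 7: TBSCl and imidazole in DMF give silyl ether F1. Epoxidation with the same (S,S)-catalyst, mCPBA and NMO gives silyl epoxide F2, which can be purified and assayed for ee. TBAF buffered with AcOH, then catalytic CSA at −40 °C, releases the phenol and effects the 6-endo closure. The route is rejoined at 9.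

3. Step 11 (double esterification). The chain alcohol is flanked by a diarylmethine and a 2,6-dioxygenated benzyl group and may resist acylation. Fallback: install the chain gallate before the crowded C–C bond exists. It sets out from 13: MgBr2·OEt2 opens the epoxide at the benzylic carbon with inversion to give bromohydrin F6. Its unhindered alcohol is esterified with 15 (DCC, DMAP) to give bromo gallate F7. AgOTf with 10 then ionises the bromide with participation of the ester carbonyl (cis-dioxolanylium ion), and C6 attacks with a second inversion. This gives the same chain configuration as step 10, with the ester already in place, in mono-gallate F8. Acylation of the remaining flavan 3-OH with 15 rejoins the route at 16.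

**Further compounds**

F1 | step 5 | tert-butyl{3,5-bis(benzyloxy)-2-[(Z)-3-(3,4,5-tris(benzyloxy)phenyl)prop-2-en-1-yl]phenoxy}dimethylsilane | CC(C)(C)[Si](C)(C)Oc1cc(OCc2ccccc2)cc(OCc2ccccc2)c1C/C=C\c1cc(OCc2ccccc2)c(OCc2ccccc2)c(OCc2ccccc2)c1
F2 | step 5 | tert-butyl{3,5-bis(benzyloxy)-2-{[(2R,3S)-3-(3,4,5-tris(benzyloxy)phenyl)oxiran-2-yl]methyl}phenoxy}dimethylsilane | CC(C)(C)[Si](C)(C)Oc1cc(OCc2ccccc2)cc(OCc2ccccc2)c1C[C@H]1O[C@H]1c1cc(OCc2ccccc2)c(OCc2ccccc2)c(OCc2ccccc2)c1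
F3 | step 10 | 3,5-bis(benzyloxy)-2-bromo-6-{3-[3,4,5-tris(benzyloxy)phenyl]prop-2-yn-1-yl}phenol | Oc1c(Br)c(OCc2ccccc2)cc(OCc2ccccc2)c1CC#Cc1cc(OCc2ccccc2)c(OCc2ccccc2)c(OCc2ccccc2)c1
F4 | step 10 | (1R,2S)-1-{2,6-bis(benzyloxy)-3-bromo-4-hydroxy-5-[3-(3,4,5-tris(benzyloxy)phenyl)prop-2-yn-1-yl]phenyl}-1-[3,4,5-tris(benzyloxy)phenyl]-3-[2,4,6-tris(benzyloxy)-3,5-dibromophenyl]propan-2-ol | O[C@@H](Cc1c(OCc2ccccc2)c(Br)c(OCc2ccccc2)c(Br)c1OCc1ccccc1)[C@H](c1cc(OCc2ccccc2)c(OCc2ccccc2)c(OCc2ccccc2)c1)c1c(OCc2ccccc2)c(Br)c(O)c(CC#Cc2cc(OCc3ccccc3)c(OCc3ccccc3)c(OCc3ccccc3)c2)c1OCc1ccccc1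
F5 | step 10 | (1R,2S)-1-{2,6-bis(benzyloxy)-3-bromo-4-hydroxy-5-[(Z)-3-(3,4,5-tris(benzyloxy)phenyl)prop-2-en-1-yl]phenyl}-1-[3,4,5-tris(benzyloxy)phenyl]-3-[2,4,6-tris(benzyloxy)-3,5-dibromophenyl]propan-2-ol | O[C@@H](Cc1c(OCc2ccccc2)c(Br)c(OCc2ccccc2)c(Br)c1OCc1ccccc1)[C@H](c1cc(OCc2ccccc2)c(OCc2ccccc2)c(OCc2ccccc2)c1)c1c(OCc2ccccc2)c(Br)c(O)c(C/C=C\c2cc(OCc3ccccc3)c(OCc3ccccc3)c(OCc3ccccc3)c2)c1OCc1ccccc1
F6 | step 11 | (1S,2S)-1-bromo-1-[3,4,5-tris(benzyloxy)phenyl]-3-[2,4,6-tris(benzyloxy)-3,5-dibromophenyl]propan-2-ol | O[C@@H](Cc1c(OCc2ccccc2)c(Br)c(OCc2ccccc2)c(Br)c1OCc1ccccc1)[C@@H](Br)c1cc(OCc2ccccc2)c(OCc2ccccc2)c(OCc2ccccc2)c1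
F7 | step 11 | (1S,2S)-1-bromo-1-[3,4,5-tris(benzyloxy)phenyl]-3-[2,4,6-tris(benzyloxy)-3,5-dibromophenyl]propan-2-yl 3,4,5-tris(benzyloxy)benzoate | O=C(O[C@@H](Cc1c(OCc2ccccc2)c(Br)c(OCc2ccccc2)c(Br)c1OCc1ccccc1)[C@@H](Br)c1cc(OCc2ccccc2)c(OCc2ccccc2)c(OCc2ccccc2)c1)c1cc(OCc2ccccc2)c(OCc2ccccc2)c(OCc2ccccc2)c1
F8 | step 11 | (1R,2S)-1-{(2R,3R)-5,7-bis(benzyloxy)-8-bromo-3-hydroxy-2-[3,4,5-tris(benzyloxy)phenyl]chroman-6-yl}-1-[3,4,5-tris(benzyloxy)phenyl]-3-[2,4,6-tris(benzyloxy)-3,5-dibromophenyl]propan-2-yl 3,4,5-tris(benzyloxy)benzoate | O=C(O[C@@H](Cc1c(OCc2ccccc2)c(Br)c(OCc2ccccc2)c(Br)c1OCc1ccccc1)[C@H](c1cc(OCc2ccccc2)c(OCc2ccccc2)c(OCc2ccccc2)c1)c1c(OCc2ccccc2)c(Br)c2c(c1OCc1ccccc1)C[C@@H](O)[C@@H](c1cc(OCc3ccccc3)c(OCc3ccccc3)c(OCc3ccccc3)c1)O2)c1cc(OCc2ccccc2)c(OCc2ccccc2)c(OCc2ccccc2)c1
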